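**Retrosynthetic overview**

The target is read as epiafzelechin-(4β→6)-(−)-epicatechin 3-O-gallate. The last disconnections are the eleven O-benzyl groups and a C8 bromine cap (hydrogenolysis), then the interflavan C4–C6 bond (Friedel–Crafts alkylation of a bromine-capped, galloylated (−)-epicatechin by the upper-unit C4 cation, which sets C4).
The upper unit is taken back to the achiral flavonol oxidation level; one enantioselective syn-hydrogenation of C2=C3 and C4=O then sets C2 and C3 (cis) and leaves C4–OH as the leaving group.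
Ring C of the flavonol is closed in the key step: C2–C3 by Claisen-type C-acylation of a ketone enolate with the ring B aroyl chloride, O1–C8a by intramolecular SNAr of the resulting diketonate, and the C5 and C7 ethers by two further SNAr reactions in the same flask.
Enabling feature: ring A is a phloroglucinol ring whose three oxygens (O1 on C8a, O on C5, O on C7) all sit ortho or para to C4a. With C4 as a ketone, a 2,4,6-trifluorophenyl group therefore has every C–F bond activated by the C4 carbonyl, and O1 and the C4 oxygen are 1,3-related across C2–C3 like the oxygens of a 1,3-diketone.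
Ring order: rings A and B of the upper unit and all rings of the lower unit are bought; upper ring C is formed in step 2; the two flavan units are joined in step 7.

Key step: step 2

Remark on the chemistry: the flavan-4-ol of step 3 is drawn as the all-cis isomer expected from syn-hydrogenation, but either C4 epimer would serve, because C4 is ionised in step 7.

**Route**

Step 1
Reactants: 1 1,3,5-trifluorobenzene; 2 2-(benzyloxy)-N-methoxy-N-methylacetamide
Product: 4 2-(benzyloxy)-1-(2,4,6-trifluorophenyl)ethan-1-one, via trifluorophenyllithium 3 (not isolated)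
Conditions: n-BuLi, THF, −78 °C; then 2, −78 °C; aq. NH4Cl
Reagents that add atoms: none
Why: Deprotonation between two fluorines (all three ring C–H are equivalent) gives an aryllithium that is acylated once through the chelated tetrahedral intermediate of the Weinreb ketone synthesis; no stereocenter is formed.

Step 2
Reactants: 4 2-(benzyloxy)-1-(2,4,6-trifluorophenyl)ethan-1-one; 5 4-(benzyloxy)benzoyl chloride
Product: 8 3,5,7-tris(benzyloxy)-2-[4-(benzyloxy)phenyl]-4H-chromen-4-one, via lithium diketonate 6 (not isolated), via difluoroflavonol ether 7 (not isolated)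
Conditions: LiN(SiMe3)2 (2.2 equiv), THF, −78 °C; 5, −78 → 25 °C, then 50 °C; then BnONa (from BnOH and NaH, 2.5 equiv), DMF, 25 → 50 °C
Reagents that add atoms: benzyl alcohol OCc1ccccc1
Why: The lithium enolate of 4 is C-acylated by 5 (Claisen-type, forming C2–C3) and the second equivalent of base converts the 1,3-diketone into chelated diketonate 6, whose enolate oxygen on C2 adds to C8a, the ortho C–F carbon, and expels fluoride from the Meisenheimer intermediate to give chromone 7; sodium benzyloxide then replaces the C5 fluorine (ortho to C4=O) and the C7 fluorine (para) by two further SNAr reactions. The closest known reaction types are the base-induced cyclisation of 1-(2-fluoroaryl)-1,3-diketones to chromones and of 2-fluorobenzoyl enaminones to 4-quinolones, and alkoxide SNAr on fluoroarenes. Ring C closes by a 6-exo-trig addition of O1 to C8a (the C8a=C8 π bond lies outside the forming ring) followed by elimination of fluoride. No stereocenter is created, and this is intended: C2 and C3 of a C4 ketone would be open to retro-aldol cleavage and enolisation under the basic ring-closing conditions, so they are introduced in step 3 from a planar precursor. The step needs C- rather than O-acylation, which the lithium enolate in THF should favour, and any enol ester should be transacylated by the excess enolate. There is no regiochemical choice in the ring closure (the two ortho fluorines are equivalent by symmetry) or in the ether formation (both remaining fluorines must be replaced, and both are activated by the C4 carbonyl).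

Step 3
Reactants: 8 3,5,7-tris(benzyloxy)-2-[4-(benzyloxy)phenyl]-4H-chromen-4-one
Product: 9 (2R,3R,4R)-3,5,7-tris(benzyloxy)-2-[4-(benzyloxy)phenyl]-3,4-dihydro-2H-chromen-4-ol (2,3-cis, 3,4-cis)
Conditions: H2 (100 bar), Ru(cod)(2-methylallyl)2 (5 mol%), 1,3-bis[(1R)-1-(naphthalen-1-yl)ethyl]-4,5-dihydroimidazolium tetrafluoroborate (10 mol%), KOt-Bu (15 mol%), toluene, 25–40 °C
Reagents that add atoms: none
Why: Proposed new method: a chiral Ru–NHC hydride should add H2 syn across the tetrasubstituted C2=C3 bond of the benzopyranone on the catalyst-selected enantioface (setting C2 and C3 together, hence 2,3-cis; the ligand antipode is to be chosen for the 2R,3R series) and then reduce C4=O from the same face to the all-cis alcohol; the closest known reaction type is the Ru–NHC-catalysed enantioselective hydrogenation of 3-unsubstituted flavones to cis-flavan-4-ols, supported by the all-cis outcome of heterogeneous hydrogenation of flavonol ethers, and what is new is the 3-alkoxy, tetrasubstituted C=C bond.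

Step 4
Reactants: 10 (−)-epicatechin
Product: 11 (2R,3R)-5,7-bis(benzyloxy)-2-[3,4-bis(benzyloxy)phenyl]-3,4-dihydro-2H-chromen-3-ol
Conditions: BnBr (4.4 equiv), K2CO3, DMF, 0 → 25 °C
Reagents that add atoms: benzyl bromide BrCc1ccccc1
Why: Williamson etherification of the four phenols only, since K2CO3 does not deprotonate the aliphatic 3-OH; both stereocenters come unchanged from the chiral pool.

Step 5
Reactants: 11 (2R,3R)-5,7-bis(benzyloxy)-2-[3,4-bis(benzyloxy)phenyl]-3,4-dihydro-2H-chromen-3-ol
Product: 12 (2R,3R)-5,7-bis(benzyloxy)-2-[3,4-bis(benzyloxy)phenyl]-8-bromo-3,4-dihydro-2H-chromen-3-ol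
Conditions: NBS (1.0 equiv), CH2Cl2, −78 → 0 °C
Reagents that add atoms: N-bromosuccinimide O=C1CCC(=O)N1Br
Why: Electrophilic aromatic bromination should occur at C8, the more reactive and less hindered of the two free ring A positions, leaving C6 as the only nucleophilic site for step 7; no stereocenter is touched.

Step 6
Reactants: 12 (2R,3R)-5,7-bis(benzyloxy)-2-[3,4-bis(benzyloxy)phenyl]-8-bromo-3,4-dihydro-2H-chromen-3-ol; 13 3,4,5-tris(benzyloxy)benzoic acid
Product: 14 (2R,3R)-5,7-bis(benzyloxy)-2-[3,4-bis(benzyloxy)phenyl]-8-bromo-3,4-dihydro-2H-chromen-3-yl 3,4,5-tris(benzyloxy)benzoate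
Conditions: DCC, DMAP (cat.), CH2Cl2, 25 °C
Reagents that add atoms: none
Why: Steglich esterification acylates the only free hydroxyl on oxygen, so the C3–O bond and its configuration are retained.

Step 7
Reactants: 9 (2R,3R,4R)-3,5,7-tris(benzyloxy)-2-[4-(benzyloxy)phenyl]-3,4-dihydro-2H-chromen-4-ol; 14 (2R,3R)-5,7-bis(benzyloxy)-2-[3,4-bis(benzyloxy)phenyl]-8-bromo-3,4-dihydro-2H-chromen-3-yl 3,4,5-tris(benzyloxy)benzoate
Product: 15 14 carrying at C6 the (2R,3R)-3,5,7-tris(benzyloxy)-2-[4-(benzyloxy)phenyl]chroman-4-yl group, 4β-linked (upper unit 2,3-cis, 3,4-trans)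
Conditions: Me3SiOTf (0.3 equiv), 4 Å molecular sieves, CH2Cl2, −78 → −40 °C; 14 (3 equiv), slow addition of 9
Reagents that add atoms: none
Why: Lewis-acid ionisation of the C4–OH gives a benzylic cation stabilised by the 5- and 7-alkoxy groups, and Friedel–Crafts alkylation by C6 of 14 (C8 is blocked by bromine) should occur anti to the C3 benzyloxy and C2 aryl groups, setting the new C4 stereocenter 4β (3,4-trans).

Step 8
Reactants: 15 protected 4β→6 dimer
Product: 16 epiafzelechin-(4β→6)-(−)-epicatechin 3-O-gallate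
Conditions: H2 (1 atm), Pd(OH)2/C, Et3N, THF/MeOH/H2O, 25 °C
Reagents that add atoms: none
Why: Hydrogenolysis should remove the eleven benzyl ethers and the C8 bromine in one operation, Et3N trapping HBr so that the acid-labile interflavan bond and the gallate survive; no stereocenter is touched.

**Compound list**

1 | 1,3,5-trifluorobenzene | Fc1cc(F)cc(F)c1 | starting material
2 | 2-(benzyloxy)-N-methoxy-N-methylacetamide | CON(C)C(=O)COCc1ccccc1 | starting material
3 | (2,4,6-trifluorophenyl)lithium | [Li]c1c(F)cc(F)cc1F | intermediate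
4 | 2-(benzyloxy)-1-(2,4,6-trifluorophenyl)ethan-1-one | O=C(COCc1ccccc1)c1c(F)cc(F)cc1F | intermediate
5 | 4-(benzyloxy)benzoyl chloride | O=C(Cl)c1ccc(OCc2ccccc2)cc1 | starting material
6 | lithium enolate of 2-(benzyloxy)-1-[4-(benzyloxy)phenyl]-3-(2,4,6-trifluorophenyl)propane-1,3-dione | [Li]OC(=C(OCc1ccccc1)C(=O)c1c(F)cc(F)cc1F)c1ccc(OCc2ccccc2)cc1 | intermediate
7 | 3-(benzyloxy)-2-[4-(benzyloxy)phenyl]-5,7-difluoro-4H-chromen-4-one | O=c1c(OCc2ccccc2)c(-c2ccc(OCc3ccccc3)cc2)oc2cc(F)cc(F)c12 | intermediate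
8 | 3,5,7-tris(benzyloxy)-2-[4-(benzyloxy)phenyl]-4H-chromen-4-one | O=c1c(OCc2ccccc2)c(-c2ccc(OCc3ccccc3)cc2)oc2cc(OCc3ccccc3)cc(OCc3ccccc3)c12 | intermediate
9 | (2R,3R,4R)-3,5,7-tris(benzyloxy)-2-[4-(benzyloxy)phenyl]-3,4-dihydro-2H-chromen-4-ol (all-cis) | O[C@@H]1c2c(OCc3ccccc3)cc(OCc3ccccc3)cc2O[C@H](c2ccc(OCc3ccccc3)cc2)[C@@H]1OCc1ccccc1 | intermediate
10 | (−)-epicatechin, (2R,3R)-2-(3,4-dihydroxyphenyl)-3,4-dihydro-2H-chromene-3,5,7-triol | O[C@@H]1Cc2c(cc(O)cc2O)O[C@@H]1c1ccc(O)c(O)c1 | starting material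
11 | (2R,3R)-5,7-bis(benzyloxy)-2-[3,4-bis(benzyloxy)phenyl]-3,4-dihydro-2H-chromen-3-ol | O[C@@H]1Cc2c(cc(OCc3ccccc3)cc2OCc3ccccc3)O[C@@H]1c1ccc(OCc3ccccc3)c(OCc3ccccc3)c1 | intermediate
12 | (2R,3R)-5,7-bis(benzyloxy)-2-[3,4-bis(benzyloxy)phenyl]-8-bromo-3,4-dihydro-2H-chromen-3-ol | O[C@@H]1Cc2c(c(Br)c(OCc3ccccc3)cc2OCc3ccccc3)O[C@@H]1c1ccc(OCc3ccccc3)c(OCc3ccccc3)c1 | intermediate
13 | 3,4,5-tris(benzyloxy)benzoic acid | OC(=O)c1cc(OCc2ccccc2)c(OCc2ccccc2)c(OCc2ccccc2)c1 | starting material
14 | (2R,3R)-5,7-bis(benzyloxy)-2-[3,4-bis(benzyloxy)phenyl]-8-bromo-3,4-dihydro-2H-chromen-3-yl 3,4,5-tris(benzyloxy)benzoate | O=C(O[C@@H]1Cc2c(c(Br)c(OCc3ccccc3)cc2OCc3ccccc3)O[C@@H]1c1ccc(OCc3ccccc3)c(OCc3ccccc3)c1)c1cc(OCc2ccccc2)c(OCc2ccccc2)c(OCc2ccccc2)c1 | intermediate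
15 | 14 carrying at C6 the (2R,3R)-3,5,7-tris(benzyloxy)-2-[4-(benzyloxy)phenyl]chroman-4-yl group, 4β-linked (upper unit 2,3-cis, 3,4-trans) | O=C(O[C@@H]1Cc2c(c(Br)c(OCc5ccccc5)c([C@H]3c4c(OCc5ccccc5)cc(OCc5ccccc5)cc4O[C@H](c4ccc(OCc5ccccc5)cc4)[C@@H]3OCc5ccccc5)c2OCc5ccccc5)O[C@@H]1c1ccc(OCc5ccccc5)c(OCc5ccccc5)c1)c1cc(OCc5ccccc5)c(OCc5ccccc5)c(OCc5ccccc5)c1 | intermediate
16 | epiafzelechin-(4β→6)-(−)-epicatechin 3-O-gallate; (2R,3R)-2-(3,4-dihydroxyphenyl)-5,7-dihydroxy-6-[(2R,3R,4S)-3,5,7-trihydroxy-2-(4-hydroxyphenyl)-3,4-dihydro-2H-chromen-4-yl]-3,4-dihydro-2H-chromen-3-yl 3,4,5-trihydroxybenzoate | O=C(O[C@@H]1Cc2c(cc(O)c([C@H]3c4c(O)cc(O)cc4O[C@H](c4ccc(O)cc4)[C@@H]3O)c2O)O[C@@H]1c1ccc(O)c(O)c1)c1cc(O)c(O)c(O)c1 | target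

**Step count and risks**

Total step count: 8. Longest linear sequence: 5 steps (steps 1, 2, 3, 7, 8; the lower-unit branch through steps 4, 5, 6, 7, 8 is equally long).

Steps most likely to fail:

1. Step 3 (proposed new method). The tetrasubstituted, alkoxy-substituted C2=C3 bond may resist hydride insertion or be reduced with poor enantioface discrimination, and reduction may stop at the ketone. Fallback with known chemistry, setting out from 8: heterogeneous hydrogenation over PtO2 in EtOAc (syn-addition to one face of the planar benzopyranone; platinum largely spares benzyl aryl ethers) should give the all-cis flavan-4-ol as a racemate, that is 9 together with its (2S,3S,4S)-enantiomer F1. The racemate is coupled with enantiopure 14 under the conditions of step 7, the unwanted diastereomeric dimer with the 2S,3S,4α upper unit F2 is removed by chromatography, and the route is rejoined at 15. Stereocontrol then rests on resolution by the chiral lower unit instead of on the catalyst.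

2. Step 7. The cation may be alkylated by the unsubstituted C6 and C8 positions of a second molecule of the electrophile, attack by the hindered, bromine-deactivated C6 of 14 may be slow, and the cation may lose the C3 proton to give a flav-3-ene. Fallback, setting out from 9: NBS (2.1 equiv) in CH2Cl2 at −78 °C blocks both free ring A positions of the electrophile and gives the 6,8-dibromo flavan-4-ol F3, which cannot self-condense. F3 is coupled with 14 at near-equimolar ratio (BF3·OEt2, CH2Cl2, −30 °C) to give the tribromo dimer F4, and hydrogenolysis of F4 under the conditions of step 8 removes all three bromines with the benzyl groups and rejoins the route at 16.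

3. Step 2. The enolate may be acylated on oxygen instead of carbon, and the pyranone may be opened or cleaved (retro-Claisen) by alkoxide during the benzyloxide stage. Fallback, setting out from 4: aldol addition to 4-(benzyloxy)benzaldehyde with in-flask SNAr ring closure (K2CO3, DMF, 60 °C) should give the racemic 2,3-trans 3-(benzyloxy)-5,7-difluoroflavanone F5. Dehydrogenation (I2, DMSO, 110 °C) removes both stereocenters and gives 7, now isolated, and separate treatment of 7 with BnONa in DMF at 25 °C rejoins the route at 8.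

Further compounds
F1 | step 3 | (2S,3S,4S)-3,5,7-tris(benzyloxy)-2-[4-(benzyloxy)phenyl]-3,4-dihydro-2H-chromen-4-ol (enantiomer of 9) | O[C@H]1c2c(OCc3ccccc3)cc(OCc3ccccc3)cc2O[C@@H](c2ccc(OCc3ccccc3)cc2)[C@H]1OCc1ccccc1
F2 | step 3 | diastereomer of 15 in which the upper unit is 2S,3S and 4α-linked | O=C(O[C@@H]1Cc2c(c(Br)c(OCc5ccccc5)c([C@@H]3c4c(OCc5ccccc5)cc(OCc5ccccc5)cc4O[C@@H](c4ccc(OCc5ccccc5)cc4)[C@H]3OCc5ccccc5)c2OCc5ccccc5)O[C@@H]1c1ccc(OCc5ccccc5)c(OCc5ccccc5)c1)c1cc(OCc5ccccc5)c(OCc5ccccc5)c(OCc5ccccc5)c1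
F3 | step 7 | (2R,3R,4R)-3,5,7-tris(benzyloxy)-2-[4-(benzyloxy)phenyl]-6,8-dibromo-3,4-dihydro-2H-chromen-4-ol | O[C@@H]1c2c(OCc3ccccc3)c(Br)c(OCc3ccccc3)c(Br)c2O[C@H](c2ccc(OCc3ccccc3)cc2)[C@@H]1OCc1ccccc1
F4 | step 7 | 15 with additional bromine atoms at C6 and C8 of the upper unit | O=C(O[C@@H]1Cc2c(c(Br)c(OCc5ccccc5)c([C@H]3c4c(OCc5ccccc5)c(Br)c(OCc5ccccc5)c(Br)c4O[C@H](c4ccc(OCc5ccccc5)cc4)[C@@H]3OCc5ccccc5)c2OCc5ccccc5)O[C@@H]1c1ccc(OCc5ccccc5)c(OCc5ccccc5)c1)c1cc(OCc5ccccc5)c(OCc5ccccc5)c(OCc5ccccc5)c1
F5 | step 2 | rac-(2R,3R)-3-(benzyloxy)-2-[4-(benzyloxy)phenyl]-5,7-difluoro-2,3-dihydro-4H-chromen-4-one (2,3-trans; one enantiomer drawn) | O=C1c2c(F)cc(F)cc2O[C@H](c2ccc(OCc3ccccc3)cc2)[C@H]1OCc1ccccc1
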